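## Structural features

The target joins two rings through a single methylene carbon: a fully substituted 4-hydroxy-2-pyranone (O1, lactone carbonyl C2, C3 carrying the bridge, C4 hydroxyl, C5 methyl, C6 ethyl) and a hexasubstituted benzene (C1' bridge, C2' OH, C3' prenyl, C4' OH, C5' (R)-2-methylbutanoyl, C6' OMe). The only stereocenter is the α-carbon of the aryl ketone. It is tertiary and enolizable and has no neighbouring stereocenter to hold it, so it has to come from (R)-2-methylbutanoic acid after the last strongly basic step. The prenyl group lies between two phenolic oxygens and closes to a chroman under protic or strong Lewis acid, and a free C2' hydroxyl would lactonize onto any ester on the bridge side chain. The three ring oxygens are mutually meta and must end up different (free at C2' and C4', methyl ether at C6'), and no ring carbon is unsubstituted. The real difficulty is therefore a regiochemically unambiguous hexasubstituted arene with differentiated oxygens, not the pyranone. The key step exploits this: four ring carbons (C4', C1', C6', C5') come from a cyclobutenone and two (C3', C2') from an ynol ether. The oxygens thus arrive as free hydroxyl, silyl ether and methyl ether, with the bridge carbon and the prenyl group already in place.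

## Logic of the disconnections

23 to 22: the C2'–O–Si bond is the last to be cleaved in the forward direction. The silyl group is kept to the end because it stops the C2' oxygen from lactonizing onto the side-chain ester, blocks one of the two oxygens that could add to the prenyl double bond, and leaves the C4' hydroxyl as the only acylable phenol. The gain is in chemoselectivity, not in atoms. The forward step needs a buffered fluoride source so that the enolizable stereocenter is not epimerized.

22 to 21: the C5'–C(=O) bond is cut and the acyl group is returned to the C4' oxygen. C5' is the only open ring carbon and is ortho to that oxygen, so an O-to-C acyl shift has a single regiochemical outcome and carries the stereocenter over intact. The arene loses its sixth substituent. The forward step must run cold, with an acid scavenger, so that the prenyl group, the silyl ether and the α-hydrogen survive.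

21 to 19 and 20: the ester C(=O)–O bond is cut, which traces the stereocenter to the chiral-pool acid. The cut is placed after the last enolate step so that the stereocenter never meets a strong base. The forward step must put the acyl group on the phenol oxygen and not on the more acidic pyranone hydroxyl, and must avoid ketene formation.

19 to 17 through 18: the O1–C2 lactone bond and the C5–C6 bond of the pyranone are cut. A 3,5-diketo ester lactonizes under mild base, so the heterocycle reduces to a β-keto ester and a three-carbon acyl donor. The forward step needs γ-selective acylation of a polyanion and must avoid Claisen carbocyclization of 18.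

17 to 16: the pyranone C3–C4 bond is cut. C3 is the α-carbon of the propanoate that leaves the benzannulation, so the whole heterocycle is traced to an ester side chain. The forward step is an ester-enolate acylation next to a free phenoxide, which calls for an acyl donor that phenoxides do not attack.

16 to 6 and 11: the C3'–C4' and C1'–C2' bonds are cut and the benzene ring is opened. The C4'–C5' bond is formally broken and re-formed. A pentasubstituted benzene with three different oxygens becomes a four-membered ring and an alkyne. The forward step needs one orientation of a ketene–alkyne [2+2] addition and thermal opening of a donor-stabilized cyclobutenone.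

6 to 3 and 4 through 5: the bond between ring C2 and the side-chain CH2 is cut as an sp2–sp3 cross-coupling. The α-carbon of a 3-alkoxycyclobutenone is easy to halogenate, and an ester-bearing alkylzinc does not add to the strained ketone. The forward coupling must be faster than β-hydride loss and ring degradation.

3 to 2 to 1: the O-methyl bond is traced to an O-ethyl bond by alkoxy exchange, and the C2–Br bond to C2–H. Both operations act on the polarized vinylogous ester of a commercial four-carbon ring. The forward steps must leave the strained carbonyl intact.

11 to 8 to 7: the alkyne C–O and O–Si bonds are cut back to a terminal alkyne, then the propargylic C–C bond back to the prenyl halide and a two-carbon acetylide. The forward steps need substitution at the primary allylic carbon and O-silylation (not C-silylation) of the ynolate.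

## Other disconnections considered

Alternative 1: aryne carboxylate insertion.
- Cut: the C4'–O and C5'–C(=O) bonds together, through a C4'–C5' aryne.
- Forward key step: the ortho-silylaryl triflate A1, CsF and acid 20 give the aryne. The carboxylate adds through oxygen at C4', and the C5' aryl anion takes the acyl group from that oxygen to give the ortho-hydroxyaryl ketone A2.
- In favour: the acyl/hydroxyl pair is set in one fluoride-triggered step with no Lewis acid near the prenyl group and no strong base near the stereocenter. On this point the alternative is better than the chosen plan, whose C5' acylation (step 10) is its weakest non-key step.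
- Against: A1 is itself a pentasubstituted benzene with five different groups, so the regiochemical problem is moved, not solved. The carboxylate must attack the aryne carbon next to the prenyl group, which is electronically preferred but the more hindered end. Free acid could protonate the aryl anion before acyl transfer. A2 still lacks the bridge: C1' must be joined to pyranone A3 through a one-carbon electrophile, which tends to give symmetrical methylene-bis products. The MOM group must then be removed with acid next to the prenyl group.
- Comparison: both plans rely on polar regiocontrol (ynol ether polarity against aryne distortion). The chosen plan builds the ring with the bridge carbon attached, whereas this one decorates a preformed ring. In convergence it is equal. In step count it is expected to be equal or longer once A1, A3 and the bridging are included.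

Alternative 2: pyranone from 3-pentanone and a benzylmalonyl unit.
- Cut: the pyranone C4–C5 and C2–O1 bonds.
- Forward key step: the trimethylsilyl enol ether A4 is C-acylated by the arylmethylmalonyl dichloride A5 and the enol lactonizes, giving the bis(methoxymethyl) ether A6.
- In favour: the heterocycle forms in one step from a symmetrical ketone, so it has no regiochemical question. This is better than the two acylations of the chosen plan. The aromatic half could carry its acyl group from an early Friedel–Crafts step, before the prenyl group is present. On the timing of the acylation it is also better.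
- Against: A5 combines a diacid chloride with two acetal ethers, a prenyl group and an enolizable stereogenic ketone. Making it, and the HCl and Me3SiCl released in the condensation, would threaten the acetals and then the prenyl group. The monosubstituted malonyl dichloride loses HCl readily to a chlorocarbonyl ketene, and any base added against the acid endangers the stereocenter. The ketone must also survive the malonate alkylation and saponification that precede A5. A6 then needs two acid deprotections beside the prenyl group, where the chosen plan ends with a buffered fluoride.
- Comparison: both plans attach pyranone C3 through the benzylic carbon. The enolate chemistry of the chosen plan is strongly basic but never acidic, which suits the silyl ether and the prenyl group. The hexasubstituted arene half would still have to be made by stepwise substitution of a phloroglucinol, so the total is not expected to be shorter.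

Alternative 3: methoxy-masked tetraketide folded by Claisen cyclization.
- Cut: the C5'–C4' ring bond (C6–C1 of the chain).
- Forward key step: NaOMe in methanol converts the linear ester A7 into its C6 dienolate, which attacks the C1 ester; loss of methanol and enolization give the arene A8.
- In favour: the position of the methyl ether is encoded by the enol ether, the prenyl group is placed by ordinary β-keto ester alkylation, and the reagents are cheap. On placement of the prenyl group and on reagent cost it is equal to the chosen plan. It also closes the same ring bond that the benzannulation re-forms.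
- Against: the stereocenter C8 is α to the C7 ketone that must be enolized toward C6 under equilibrating methoxide, so loss of configuration is the expected process. Aldol closure of C2 onto C7 competes with the Claisen mode. A8 again lacks the bridge carbon and needs the same one-carbon coupling as in alternative 1.
- Comparison: an equilibrating ionic cyclization is set against a neutral pericyclic cascade in which the stereocenter is not yet present. On step count it is expected to be about equal. On stereochemical security it is inferior.

Key step: step 6

Remark on the chemistry: the atom mapping of the benzannulation was checked against its mechanism (cyclobutenone C1 to C4', C2 to C1', C3 to C6', C4 to C5'; alkyne carbons to C3' and C2'). Compounds 6, 11 and 16 are regiochemically consistent as drawn and need no correction. The methine centres of 17 and 18 are formed without control because they vanish in 19. Ethynylmagnesium bromide and N-methoxy-N-methylpropanamide are taken as purchasable reagents.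

Step 1
Reactants: 1 3-ethoxycyclobut-2-en-1-one
Product: 2 2-bromo-3-ethoxycyclobut-2-en-1-one
Conditions: NBS (1.05 equiv), CH2Cl2, 0 °C, dark
Reagents that add atoms: N-bromosuccinimide, O=C1CCC(=O)N1Br
Why: Electrophilic α-halogenation of a vinylogous ester; C2 is the nucleophilic β-carbon of the enol ether, and loss of the proton restores the conjugated enone, as with 3-alkoxycyclohexenones.

Step 2
Reactants: 2 2-bromo-3-ethoxycyclobut-2-en-1-one
Product: 3 2-bromo-3-methoxycyclobut-2-en-1-one
Conditions: MeOH (solvent), camphorsulfonic acid (5 mol%), rt; concentrate and repeat once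
Reagents that add atoms: methanol, CO
Why: Acid-catalysed vinylogous transesterification (addition–elimination at C3), driven by methanol as solvent. It is done on the bromide because 2 is less volatile than the parent enone and its C3 is more electrophilic.

Step 3
Reactants: 3 2-bromo-3-methoxycyclobut-2-en-1-one; 4 methyl 3-bromopropanoate
Product: 6 methyl 3-(2-methoxy-4-oxocyclobut-1-en-1-yl)propanoate, via zinc homoenolate 5 (not isolated)
Conditions: 4, Zn, LiCl, THF, 40 °C; then 3, Pd(OAc)2 (2 mol%), SPhos (4 mol%), THF, rt
Reagents that add atoms: none
Why: Negishi sp2–sp3 coupling of an α-bromoenone with an ester-stabilised alkylzinc, whose internal carbonyl coordination suppresses β-hydride loss. Zerovalent palladium formed from Pd(OAc)2 and SPhos inserts into the C–Br bond, and the alkylzinc does not add to the strained ketone.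

Step 4
Reactants: 7 1-bromo-3-methylbut-2-ene
Product: 8 5-methylhex-4-en-1-yne
Conditions: HC≡CMgBr (2.5 equiv), CuBr·SMe2 (5 mol%), THF, 0 → 40 °C; distilled as a solution
Reagents that add atoms: ethynylmagnesium bromide, C#C[Mg]Br
Why: Copper-catalysed allylic substitution by an alkynyl Grignard reagent, which favours attack at the unhindered primary carbon of the prenyl halide. The excess acetylide suppresses a second prenylation of the product.

Step 5
Reactants: 8 5-methylhex-4-en-1-yne
Product: 11 triisopropyl[(5-methylhex-4-en-1-yn-1-yl)oxy]silane, via lithium acetylide 9 (not isolated), via lithium ynolate 10 (not isolated)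
Conditions: n-BuLi (1.0 equiv), THF, −78 °C; t-BuOOLi (from t-BuOOH and LiN(SiMe3)2), −78 → 0 °C; i-Pr3SiOTf, −78 → 0 °C
Reagents that add atoms: tert-butyl hydroperoxide, CC(C)(C)OO; triisopropylsilyl trifluoromethanesulfonate, CC(C)[Si](C(C)C)(C(C)C)OS(=O)(=O)C(F)(F)F
Why: Oxidation of a lithium acetylide by a lithium alkyl peroxide (electrophilic oxygen transfer with loss of tert-butoxide) gives the ynolate. The bulky silyl triflate then traps it on oxygen and not on carbon, and the acetylenic C–H is removed selectively over the doubly allylic methylene at −78 °C.

Step 6
Reactants: 6 methyl 3-(2-methoxy-4-oxocyclobut-1-en-1-yl)propanoate; 11 triisopropyl[(5-methylhex-4-en-1-yn-1-yl)oxy]silane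
Product: 16 methyl 3-[4-hydroxy-6-methoxy-3-(3-methylbut-2-enyl)-2-(triisopropylsilyloxy)phenyl]propanoate, via vinylketene 12 (not isolated), via vinylcyclobutenone 13 (not isolated), via dienylketene 14 (not isolated), via cyclohexadienone 15 (not isolated)
Conditions: 11 (1.5 equiv), PhMe (0.2 M), 110 °C, sealed tube, Ar
Reagents that add atoms: none
Why: Danheiser benzannulation; the closest known type is the thermal cyclobutenone–siloxyalkyne benzannulation. Heat opens 6 by 4π conrotatory cleavage of the C1–C4 bond to vinylketene 12, whose carbonyl carbon is attacked by the alkyne carbon remote from oxygen; closure at the silyloxy-bearing carbon completes a polar [2+2] addition to 13. A second 4π opening gives dienylketene 14, and thermal disrotatory 6π electrocyclization closes the only new ring, the six-membered carbocycle, by joining the ketene carbon to the methylene terminus (the old C1–C4 pair, C4'–C5' of the target); enolization of 15 then gives the phenol. The net new skeletal bonds are C3'–C4' and C1'–C2'. No stereocenter is formed. The one selectivity required is the orientation of the [2+2] addition, and the polarization of the ynol ether secures it (nucleophilic β-carbon, oxygen-stabilised α-carbon), placing the prenyl group between the new hydroxyl and the silyl ether. The methoxy group rides on the vinyl terminus and ends as the C6' methyl ether, and the excess of 11 keeps 12 from being consumed by the product phenol.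

Step 7
Reactants: 16 methyl 3-[4-hydroxy-6-methoxy-3-(3-methylbut-2-enyl)-2-(triisopropylsilyloxy)phenyl]propanoate
Product: 17 methyl 2-{[4-hydroxy-6-methoxy-3-(3-methylbut-2-enyl)-2-(triisopropylsilyloxy)phenyl]methyl}-3-oxopentanoate (racemic at C2)
Conditions: LiN(i-Pr)2 (2.3 equiv), THF, −78 °C; EtC(O)N(OMe)Me (1.3 equiv), −78 → −20 °C; aq. NH4Cl
Reagents that add atoms: N-methoxy-N-methylpropanamide, CCC(=O)N(C)OC
Why: Crossed Claisen acylation of an ester enolate by an N-methoxy-N-methylamide (Weinreb ketone synthesis logic). The chelated tetrahedral adduct prevents over-reaction, and the lithium phenoxide, which is meta to the side chain and cannot lactonize, does not attack an amide, so the phenol needs no protection.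

Step 8
Reactants: 17 methyl 2-{[4-hydroxy-6-methoxy-3-(3-methylbut-2-enyl)-2-(triisopropylsilyloxy)phenyl]methyl}-3-oxopentanoate
Product: 19 6-ethyl-4-hydroxy-3-{[4-hydroxy-6-methoxy-3-(3-methylbut-2-enyl)-2-(triisopropylsilyloxy)phenyl]methyl}-5-methyl-2H-pyran-2-one, via diketo ester 18 (not isolated)
Conditions: LiN(i-Pr)2 (3.4 equiv), THF, −78 → 0 °C; EtC(O)N(OMe)Me (1.3 equiv), −78 → 0 °C; aq. NH4Cl work-up; crude, DBU (1.5 equiv), PhMe, 80 °C
Reagents that add atoms: N-methoxy-N-methylpropanamide, CCC(=O)N(C)OC
Why: γ-Acylation of a β-keto ester dianion (here a trianion with the phenoxide) occurs at the last-formed, most nucleophilic carbon, and the stable amide adduct releases 18 only on work-up, so no Claisen carbocyclization can occur in the basic medium. DBU then induces enol-lactonization with loss of methanol to the 4-hydroxy-2-pyranone, and the silyl ether keeps the C2' oxygen from competing for the ester.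

Step 9
Reactants: 19 6-ethyl-4-hydroxy-3-{[4-hydroxy-6-methoxy-3-(3-methylbut-2-enyl)-2-(triisopropylsilyloxy)phenyl]methyl}-5-methyl-2H-pyran-2-one; 20 (2R)-2-methylbutanoic acid
Product: 21 4-[(6-ethyl-4-hydroxy-5-methyl-2-oxo-2H-pyran-3-yl)methyl]-5-methoxy-2-(3-methylbut-2-enyl)-3-(triisopropylsilyloxy)phenyl (2R)-2-methylbutanoate
Conditions: 20 (1.2 equiv), EDC·HCl (1.4 equiv), i-Pr2NEt (2.5 equiv), DMAP (0.3 equiv), CH2Cl2, 0 °C → rt
Reagents that add atoms: none
Why: Steglich esterification; any acyl group that lands on the ionized pyranone oxygen forms a vinylogous anhydride that DMAP re-activates, so the acyl group should relay to the less acidic phenol oxygen, where the ester is thermodynamically preferred. Pyranone C3 and C5 are substituted, so no C-acylation is possible, and the stereocenter is carried in unchanged because a simple α-alkyl acid at 0 °C with catalytic DMAP has little tendency to form a ketene.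

Step 10
Reactants: 21 4-[(6-ethyl-4-hydroxy-5-methyl-2-oxo-2H-pyran-3-yl)methyl]-5-methoxy-2-(3-methylbut-2-enyl)-3-(triisopropylsilyloxy)phenyl (2R)-2-methylbutanoate
Product: 22 6-ethyl-4-hydroxy-3-({4-hydroxy-6-methoxy-5-[(2R)-2-methylbutanoyl]-3-(3-methylbut-2-enyl)-2-(triisopropylsilyloxy)phenyl}methyl)-5-methyl-2H-pyran-2-one
Conditions: TiCl4 (2.5 equiv), 2,6-di-tert-butyl-4-methylpyridine (1.5 equiv), CH2Cl2, −40 → 0 °C; aq. potassium sodium tartrate
Reagents that add atoms: none
Why: Fries rearrangement; TiCl4 ionizes the aryl ester and the acyl cation is delivered to C5', the only unsubstituted ring carbon, which is activated by the ortho methoxy and para silyloxy groups. Both oxygens flanking the prenyl group are blocked until the shift is over, and the product phenoxide is then held in a titanium chelate. The hindered pyridine removes HCl, and the acyl group migrates with its configuration intact because an acyl cation has no basic partner for enolization at low temperature.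

Step 11
Reactants: 22 6-ethyl-4-hydroxy-3-({4-hydroxy-6-methoxy-5-[(2R)-2-methylbutanoyl]-3-(3-methylbut-2-enyl)-2-(triisopropylsilyloxy)phenyl}methyl)-5-methyl-2H-pyran-2-one
Product: 23 6-ethyl-3-({2,4-dihydroxy-6-methoxy-5-[(2R)-2-methylbutanoyl]-3-(3-methylbut-2-enyl)phenyl}methyl)-4-hydroxy-5-methyl-2H-pyran-2-one
Conditions: Bu4NF (1.5 equiv), AcOH (1.5 equiv), THF, 0 °C
Reagents that add atoms: none
Why: Fluoride cleavage of an aryl silyl ether, driven by the Si–F bond. The acetic acid buffer keeps the medium near neutral, so the α-stereocenter of the aryl ketone is not enolized and the prenyl group sees no strong acid.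

Compound list

1 | 3-ethoxycyclobut-2-en-1-one | CCOC1=CC(=O)C1 | starting material
2 | 2-bromo-3-ethoxycyclobut-2-en-1-one | CCOC1=C(Br)C(=O)C1 | intermediate
3 | 2-bromo-3-methoxycyclobut-2-en-1-one | COC1=C(Br)C(=O)C1 | intermediate
4 | methyl 3-bromopropanoate | COC(=O)CCBr | starting material
5 | (3-methoxy-3-oxopropyl)zinc bromide (zinc homoenolate) | COC(=O)CC[Zn]Br | intermediate
6 | methyl 3-(2-methoxy-4-oxocyclobut-1-en-1-yl)propanoate | COC1=C(CCC(=O)OC)C(=O)C1 | intermediate
7 | 1-bromo-3-methylbut-2-ene | CC(C)=CCBr | starting material
8 | 5-methylhex-4-en-1-yne | CC(C)=CCC#C | intermediate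
9 | (5-methylhex-4-en-1-yn-1-yl)lithium (lithium acetylide) | [Li]C#CCC=C(C)C | intermediate
10 | lithium 5-methylhex-4-en-1-yn-1-olate (lithium ynolate) | [Li+].[O-]C#CCC=C(C)C | intermediate
11 | triisopropyl[(5-methylhex-4-en-1-yn-1-yl)oxy]silane | CC(C)=CCC#CO[Si](C(C)C)(C(C)C)C(C)C | intermediate
12 | methyl 5-methoxy-4-(oxomethylidene)hex-5-enoate (vinylketene) | COC(=O)CCC(=C=O)C(OC)=C | intermediate
13 | methyl 3-[1-(1-methoxyethenyl)-3-(3-methylbut-2-enyl)-4-oxo-2-(triisopropylsilyloxy)cyclobut-2-en-1-yl]propanoate (vinylcyclobutenone) | O=C1C(CC=C(C)C)=C(O[Si](C(C)C)(C(C)C)C(C)C)C1(CCC(=O)OC)C(OC)=C | intermediate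
14 | methyl (4E)-4-(1-methoxyethenyl)-9-methyl-6-(oxomethylidene)-5-(triisopropylsilyloxy)deca-4,8-dienoate (dienylketene) | O=C=C(CC=C(C)C)/C(O[Si](C(C)C)(C(C)C)C(C)C)=C(CCC(=O)OC)\C(OC)=C | intermediate
15 | methyl 3-[2-methoxy-5-(3-methylbut-2-enyl)-4-oxo-6-(triisopropylsilyloxy)cyclohexa-1,5-dien-1-yl]propanoate (cyclohexadienone) | O=C1CC(OC)=C(CCC(=O)OC)C(O[Si](C(C)C)(C(C)C)C(C)C)=C1CC=C(C)C | intermediate
16 | methyl 3-[4-hydroxy-6-methoxy-3-(3-methylbut-2-enyl)-2-(triisopropylsilyloxy)phenyl]propanoate | COC(=O)CCc1c(O[Si](C(C)C)(C(C)C)C(C)C)c(CC=C(C)C)c(O)cc1OC | intermediate
17 | methyl 2-{[4-hydroxy-6-methoxy-3-(3-methylbut-2-enyl)-2-(triisopropylsilyloxy)phenyl]methyl}-3-oxopentanoate (racemic) | CCC(=O)C(Cc1c(O[Si](C(C)C)(C(C)C)C(C)C)c(CC=C(C)C)c(O)cc1OC)C(=O)OC | intermediate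
18 | methyl 2-{[4-hydroxy-6-methoxy-3-(3-methylbut-2-enyl)-2-(triisopropylsilyloxy)phenyl]methyl}-4-methyl-3,5-dioxoheptanoate (diketo ester, stereoisomer and enol mixture) | CCC(=O)C(C)C(=O)C(Cc1c(O[Si](C(C)C)(C(C)C)C(C)C)c(CC=C(C)C)c(O)cc1OC)C(=O)OC | intermediate
19 | 6-ethyl-4-hydroxy-3-{[4-hydroxy-6-methoxy-3-(3-methylbut-2-enyl)-2-(triisopropylsilyloxy)phenyl]methyl}-5-methyl-2H-pyran-2-one | CCc1oc(=O)c(Cc2c(O[Si](C(C)C)(C(C)C)C(C)C)c(CC=C(C)C)c(O)cc2OC)c(O)c1C | intermediate
20 | (2R)-2-methylbutanoic acid | CC[C@@H](C)C(=O)O | starting material
21 | 4-[(6-ethyl-4-hydroxy-5-methyl-2-oxo-2H-pyran-3-yl)methyl]-5-methoxy-2-(3-methylbut-2-enyl)-3-(triisopropylsilyloxy)phenyl (2R)-2-methylbutanoate | CC[C@@H](C)C(=O)Oc1cc(OC)c(Cc2c(O)c(C)c(CC)oc2=O)c(O[Si](C(C)C)(C(C)C)C(C)C)c1CC=C(C)C | intermediate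
22 | 6-ethyl-4-hydroxy-3-({4-hydroxy-6-methoxy-5-[(2R)-2-methylbutanoyl]-3-(3-methylbut-2-enyl)-2-(triisopropylsilyloxy)phenyl}methyl)-5-methyl-2H-pyran-2-one | CCc1oc(=O)c(Cc2c(O[Si](C(C)C)(C(C)C)C(C)C)c(CC=C(C)C)c(O)c(C(=O)[C@H](C)CC)c2OC)c(O)c1C | intermediate
23 | 6-ethyl-3-({2,4-dihydroxy-6-methoxy-5-[(2R)-2-methylbutanoyl]-3-(3-methylbut-2-enyl)phenyl}methyl)-4-hydroxy-5-methyl-2H-pyran-2-one | CCc1oc(=O)c(Cc2c(O)c(CC=C(C)C)c(O)c(C(=O)[C@H](C)CC)c2OC)c(O)c1C | target

Total step count: 11. Longest linear sequence: 9 steps (1, 2, 3, 6, 7, 8, 9, 10, 11); the alkyne branch (4, 5) joins at step 6.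

Steps least certain to work

Step 6 (key step). The methoxy group makes 6 a vinylogous ester, which stabilises the four-membered ring against the first 4π opening. At the temperature then required, oligomerization of ketene 12 or its capture by the product phenol may outrun addition to 11. The fallback generates the same ketene at room temperature by photochemical Wolff rearrangement, the second-generation form of the benzannulation. It sets out from 11, which stays the alkyne partner, and returns to the route at 16. (1-Methoxyethenyl)zinc chloride F1, made from methyl vinyl ether with t-BuLi and then ZnCl2, is acylated by commercial methyl 5-chloro-5-oxopentanoate under Pd(PPh3)4 catalysis to give methyl 6-methoxy-5-oxohept-6-enoate F2. Detrifluoroacetylative diazo transfer (LiN(SiMe3)2, 2,2,2-trifluoroethyl trifluoroacetate; then MsN3, Et3N) at the ketone α-methylene gives methyl 4-diazo-6-methoxy-5-oxohept-6-enoate F3. Irradiation of F3 with 11 in 1,2-dichloroethane at room temperature, followed by warming to 80 °C, should release nitrogen, shift the methoxyvinyl group and deliver 12, and from it 13, 14, 15 and 16.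

Step 10. HCl formed in the rearrangement may protonate the prenyl double bond, after which a neighbouring oxygen closes a chroman. The silyl ether may be lost early, and the titanium-bound ketone may enolize with erosion of configuration. The fallback is a photo-Fries rearrangement, which runs from 21 directly to 22. Irradiation at 254 nm in degassed acetonitrile should homolyse the aryl ester C–O bond to an aryloxyl/acyl radical pair that recombines in the solvent cage at C5', the only open ortho or para carbon. No acid or base is present, and in-cage recombination is much faster than decarbonylation, so the acyl radical should keep its α-configuration. This fallback makes no new compound (F0).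

Step 3. Transmetalation of the alkylzinc to the hindered, donor-substituted vinylpalladium may be slow, which would allow reductive loss of bromine or degradation of the strained enone. The fallback builds the side chain by alkene insertion; it sets out from 3 and returns at 6. A Heck reaction of 3 with methyl acrylate (Pd(OAc)2, P(o-tol)3, Et3N, MeCN, 60 °C) gives methyl (2E)-3-(2-methoxy-4-oxocyclobut-1-en-1-yl)prop-2-enoate F4. Hydrogenation with RhCl(PPh3)3 and H2 in benzene should then reduce only the disubstituted acrylate double bond, leaving the tetrasubstituted, donor-substituted ring alkene, to give 6.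

Step 9. The acyl group may come to rest on the pyranone enol oxygen, which is the first hydroxyl to ionize, if the relay to the hindered phenol is slow. The fallback acylates both hydroxyls and then removes one; it sets out from 19 and returns at 21. With 2.5 equivalents of 20 under the same carbodiimide conditions, 19 should give the bis-ester 4-[(6-ethyl-5-methyl-4-{[(2R)-2-methylbutanoyl]oxy}-2-oxo-2H-pyran-3-yl)methyl]-5-methoxy-2-(3-methylbut-2-enyl)-3-(triisopropylsilyloxy)phenyl (2R)-2-methylbutanoate F5. Brief treatment with methanol and imidazole at 0 °C should cleave only the pyranone enol ester, a vinylogous anhydride, and leave the hindered aryl ester as 21.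

Step 2. Methanol may add to the strained carbonyl group and cleave the ring, or the compound may rest as a ketal instead of exchanging cleanly. The fallback replaces exchange by hydrolysis and O-alkylation; it sets out from 2 and returns at 3. Aqueous HCl in THF hydrolyses 2 to the vinylogous acid 2-bromo-3-hydroxycyclobut-2-en-1-one F6, and Me3SiCHN2 in methanol/toluene methylates its oxygen to give 3.

Further compounds

F1 | step 6 | (1-methoxyethenyl)zinc chloride | COC(=C)[Zn]Cl
F2 | step 6 | methyl 6-methoxy-5-oxohept-6-enoate | COC(=O)CCCC(=O)C(OC)=C
F3 | step 6 | methyl 4-diazo-6-methoxy-5-oxohept-6-enoate | COC(=O)CCC(=[N+]=[N-])C(=O)C(OC)=C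
F0 | step 10 | none | none
F4 | step 3 | methyl (2E)-3-(2-methoxy-4-oxocyclobut-1-en-1-yl)prop-2-enoate | COC(=O)/C=C/C1=C(OC)CC1=O
F5 | step 9 | 4-[(6-ethyl-5-methyl-4-{[(2R)-2-methylbutanoyl]oxy}-2-oxo-2H-pyran-3-yl)methyl]-5-methoxy-2-(3-methylbut-2-enyl)-3-(triisopropylsilyloxy)phenyl (2R)-2-methylbutanoate | CC[C@@H](C)C(=O)Oc1cc(OC)c(Cc2c(OC(=O)[C@H](C)CC)c(C)c(CC)oc2=O)c(O[Si](C(C)C)(C(C)C)C(C)C)c1CC=C(C)C
F6 | step 2 | 2-bromo-3-hydroxycyclobut-2-en-1-one | O=C1CC(O)=C1Br
A1 | alternative 1 | 3-methoxy-5-(methoxymethoxy)-6-(3-methylbut-2-enyl)-2-(trimethylsilyl)phenyl trifluoromethanesulfonate | COCOc1cc(OC)c([Si](C)(C)C)c(OS(=O)(=O)C(F)(F)F)c1CC=C(C)C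
A2 | alternative 1 | (2R)-1-[2-hydroxy-6-methoxy-4-(methoxymethoxy)-3-(3-methylbut-2-enyl)phenyl]-2-methylbutan-1-one | COCOc1cc(OC)c(C(=O)[C@H](C)CC)c(O)c1CC=C(C)C
A3 | alternative 1 | 6-ethyl-4-hydroxy-5-methyl-2H-pyran-2-one | CCc1oc(=O)cc(O)c1C
A4 | alternative 2 | trimethyl(pent-2-en-3-yloxy)silane | CC=C(CC)O[Si](C)(C)C
A5 | alternative 2 | 2-({6-methoxy-2,4-bis(methoxymethoxy)-5-[(2R)-2-methylbutanoyl]-3-(3-methylbut-2-enyl)phenyl}methyl)propanedioyl dichloride | O=C(Cl)C(Cc1c(OCOC)c(CC=C(C)C)c(OCOC)c(C(=O)[C@H](C)CC)c1OC)C(=O)Cl
A6 | alternative 2 | 6-ethyl-4-hydroxy-3-({6-methoxy-2,4-bis(methoxymethoxy)-5-[(2R)-2-methylbutanoyl]-3-(3-methylbut-2-enyl)phenyl}methyl)-5-methyl-2H-pyran-2-one | CCc1oc(=O)c(Cc2c(OCOC)c(CC=C(C)C)c(OCOC)c(C(=O)[C@H](C)CC)c2OC)c(O)c1C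
A7 | alternative 3 | methyl (5E,8R)-5-methoxy-8-methyl-2-(3-methylbut-2-enyl)-3,7-dioxodec-5-enoate | COC(=O)C(CC=C(C)C)C(=O)C/C(OC)=C\C(=O)[C@H](C)CC
A8 | alternative 3 | (2R)-1-[2,4-dihydroxy-6-methoxy-3-(3-methylbut-2-enyl)phenyl]-2-methylbutan-1-one | O=C([C@H](C)CC)c1c(O)c(CC=C(C)C)c(O)cc1OC
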